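## Retrosynthetic overview

- Target 24 comes from cross-conjugated dienone 22 by 1,4-reduction of the C4=C5 enone and protonation at C5; 22 comes from phenol 19 by dearomatising C-allylation at C3a.
- Phenol 19 comes from ester 15 by turning the C2 ester into the C2 methyl group and the C6 benzyl ether into the free C6 hydroxyl.
- The strategy rests on ring A: C2 is the single carbon between O1 and the benzylic C3, and O1 and C3 sit on the neighbouring carbons C7a and C3a of ring B. Ring A therefore opens to the four-atom ortho-quinone methide O1=C7a–C3a=C3 plus a one-carbon ylide (bonds O1–C2 and C2–C3).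
- The quinone methide precursor, sulfone 8, comes from salicylaldehyde 4 and aryl Grignard reagent 6, followed by sulfinate exchange; 4 comes from syringaldehyde 1.
- Ring order: ring B is bought as the arene, ring A is closed in step 7, and ring B is dearomatised in step 12.

Key step: step 7

Assumption: the route is written for the pseudoenantiomer of salt 11 that delivers the (2S,3S) series in step 7.

## Route

Step 1
Reactants: 1 syringaldehyde
Product: 2 4-(benzyloxy)-3,5-dimethoxybenzaldehyde
Conditions: BnBr, K2CO3, DMF, 60 °C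
Reagents that add atoms: benzyl bromide, BrCc1ccccc1
Why: Williamson O-alkylation of the only acidic hydroxyl gives a benzyl ether that marks the future C6 oxygen and can later be removed without touching the methyl ethers.

Step 2
Reactants: 2 4-(benzyloxy)-3,5-dimethoxybenzaldehyde
Product: 3 4-(benzyloxy)-2-bromo-3,5-dimethoxybenzaldehyde
Conditions: NBS, MeCN, rt, dark
Reagents that add atoms: N-bromosuccinimide, BrN1C(=O)CCC1=O
Why: Electrophilic aromatic bromination at one of the two equivalent free ring positions, each activated by an ortho and a para methoxy group, while polar dark conditions suppress radical bromination of the benzylic CH2.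

Step 3
Reactants: 3 4-(benzyloxy)-2-bromo-3,5-dimethoxybenzaldehyde
Product: 4 4-(benzyloxy)-2-hydroxy-3,5-dimethoxybenzaldehyde
Conditions: CuI (10 mol %), 1,10-phenanthroline (20 mol %), KOH, DMSO/H2O, 100 °C; then aq HCl
Reagents that add atoms: potassium hydroxide, [K+].[OH-]
Why: Copper-catalysed Ullmann-type hydroxylation of the aryl bromide, assisted by the ortho formyl group, should give the salicylaldehyde, whose phenoxide form is protected against Cannizzaro reaction until acidification.

Step 4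
Reactants: 4 4-(benzyloxy)-2-hydroxy-3,5-dimethoxybenzaldehyde; 5 5-bromo-1,2,3-trimethoxybenzene
Product: 7 rac-3-(benzyloxy)-6-[hydroxy(3,4,5-trimethoxyphenyl)methyl]-2,4-dimethoxyphenol, via Grignard reagent 6 (not isolated)
Conditions: 5 (2.5 equiv), Mg, I2 (cat.), THF, reflux; then 4, 0 °C → rt; aq NH4Cl
Reagents that add atoms: none
Why: Grignard addition to the aldehyde, in which one equivalent is spent on the phenol and a second adds to the formyl carbon of the magnesium phenoxide; the carbinol centre is left racemic on purpose because step 7 erases it.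

Step 5
Reactants: 7 rac-3-(benzyloxy)-6-[hydroxy(3,4,5-trimethoxyphenyl)methyl]-2,4-dimethoxyphenol
Product: 8 rac-3-(benzyloxy)-2,4-dimethoxy-6-[(4-methylbenzenesulfonyl)(3,4,5-trimethoxyphenyl)methyl]phenol
Conditions: TolSO2Na, p-TsOH·H2O, CH2Cl2, rt
Reagents that add atoms: sodium p-toluenesulfinate, [Na+].Cc1ccc(cc1)S([O-])=O
Why: Acid-promoted SN1 ionisation of the ortho-hydroxy, doubly benzylic carbinol and capture of the stabilised cation by sulfinate sulfur should give the bench-stable sulfone, the standard base-triggered source of an ortho-quinone methide.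

Step 6
Reactants: 9 tert-butyl bromoacetate; 10 quinine or quinidine
Product: 11 N-[2-(tert-butoxy)-2-oxoethyl]quininium or -quinidinium bromide
Conditions: THF, rt
Reagents that add atoms: none
Why: Menshutkin quaternisation at the quinuclidine nitrogen, which is far more nucleophilic than the quinoline nitrogen or the secondary hydroxyl.

Step 7
Reactants: 8 rac-3-(benzyloxy)-2,4-dimethoxy-6-[(4-methylbenzenesulfonyl)(3,4,5-trimethoxyphenyl)methyl]phenol; 11 N-[2-(tert-butoxy)-2-oxoethyl]quininium or -quinidinium bromide, whichever leads to the (2S,3S) series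
Product: 15 tert-butyl (2S,3S)-6-(benzyloxy)-5,7-dimethoxy-3-(3,4,5-trimethoxyphenyl)-2,3-dihydro-1-benzofuran-2-carboxylate, via ortho-quinone methide 12 (not isolated), via ammonium ylide 13 (not isolated), via phenoxide betaine 14 (not isolated)
Conditions: Cs2CO3 (3 equiv), CH2Cl2, 0 °C → rt
Reagents that add atoms: none
Why: Cs2CO3 deprotonates phenol 8, which expels p-toluenesulfinate by 1,4-elimination to give ortho-quinone methide 12, and it deprotonates salt 11 to the ester-stabilised ammonium ylide 13; the ylide carbon then adds in a conjugate fashion to the exocyclic carbon, forming C2–C3 and restoring aromaticity in betaine 14. The phenoxide oxygen then displaces the alkaloid at C2 in a 5-exo-tet SN2 closure, forming O1–C2 and ring A. This is the known formal [4+1] annulation of in situ ortho-quinone methides with ammonium ylides to trans-2,3-dihydrobenzofurans, with the cinchona amine as a chiral leaving group. C3 is set in the conjugate addition, where the cinchona ammonium group on the ylide carbon differentiates the two faces of the planar quinone methide, and C2 is set by the invertive closure from the anti-periplanar betaine rotamer, which places ester and aryl trans. The step needs C-attack at the exocyclic carbon in preference to a sigmatropic shift of the ylide or O-alkylation; the strongly polarised, aryl-terminated quinone methide and the soft stabilised ylide favour this. The tert-butyl ester resists attack by the alkaloid hydroxyl, and the racemic centre of 8 is lost in 12, so all stereochemical information comes from the reagent.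

Step 8
Reactants: 15 tert-butyl (2S,3S)-6-(benzyloxy)-5,7-dimethoxy-3-(3,4,5-trimethoxyphenyl)-2,3-dihydro-1-benzofuran-2-carboxylate
Product: 16 [(2S,3S)-6-(benzyloxy)-5,7-dimethoxy-3-(3,4,5-trimethoxyphenyl)-2,3-dihydro-1-benzofuran-2-yl]methanol
Conditions: LiAlH4, THF, 0 °C → rt; H2O work-up
Reagents that add atoms: none
Why: Hydride reduction of the ester to the primary alcohol, with aryl ethers inert and C2 not enolised under these non-equilibrating conditions.

Step 9
Reactants: 16 [(2S,3S)-6-(benzyloxy)-5,7-dimethoxy-3-(3,4,5-trimethoxyphenyl)-2,3-dihydro-1-benzofuran-2-yl]methanol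
Product: 17 [(2S,3S)-6-(benzyloxy)-5,7-dimethoxy-3-(3,4,5-trimethoxyphenyl)-2,3-dihydro-1-benzofuran-2-yl]methyl 4-methylbenzenesulfonate
Conditions: TsCl, Et3N, DMAP (cat.), CH2Cl2, 0 °C → rt
Reagents that add atoms: p-toluenesulfonyl chloride, Cc1ccc(cc1)S(Cl)(=O)=O
Why: Sulfonylation of the only free hydroxyl converts the primary alcohol into a leaving group.

Step 10
Reactants: 17 [(2S,3S)-6-(benzyloxy)-5,7-dimethoxy-3-(3,4,5-trimethoxyphenyl)-2,3-dihydro-1-benzofuran-2-yl]methyl 4-methylbenzenesulfonate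
Product: 18 (2R,3S)-6-(benzyloxy)-5,7-dimethoxy-2-methyl-3-(3,4,5-trimethoxyphenyl)-2,3-dihydro-1-benzofuran
Conditions: LiBHEt3, THF, 0 °C → rt
Reagents that add atoms: none
Why: SN2 displacement of the primary tosylate by hydride (Super-Hydride reduction) occurs at the exocyclic CH2, so both ring stereocentres are untouched; the descriptor at C2 changes only through substituent priorities.

Step 11
Reactants: 18 (2R,3S)-6-(benzyloxy)-5,7-dimethoxy-2-methyl-3-(3,4,5-trimethoxyphenyl)-2,3-dihydro-1-benzofuran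
Product: 19 (2R,3S)-5,7-dimethoxy-2-methyl-3-(3,4,5-trimethoxyphenyl)-2,3-dihydro-1-benzofuran-6-ol
Conditions: H2 (1 atm), 10% Pd/C, EtOAc/MeOH, rt
Reagents that add atoms: none
Why: Hydrogenolysis of the benzyl aryl ether frees the C6 phenol; the ring C2–O1 bond is not benzylic and no alkene is present yet, so nothing else is reduced.

Step 12
Reactants: 19 (2R,3S)-5,7-dimethoxy-2-methyl-3-(3,4,5-trimethoxyphenyl)-2,3-dihydro-1-benzofuran-6-ol; 20 allyltrimethylsilane
Product: 22 (2R,3S,3aS)-5,7-dimethoxy-2-methyl-3a-(prop-2-en-1-yl)-3-(3,4,5-trimethoxyphenyl)-3,3a-dihydro-1-benzofuran-6(2H)-one, via phenoxonium cation 21 (not isolated)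
Conditions: PhI(OAc)2 (1.1 equiv), allylSiMe3 (5 equiv), (CF3)2CHOH/CH2Cl2, −20 °C
Reagents that add atoms: none
Why: Two-electron oxidation of the phenol by the trivalent-iodine reagent gives cation 21, which the allylsilane should capture at the alkyl-bearing para carbon C3a (oxidative Hosomi–Sakurai-type dearomatisation) from the face opposite the neighbouring C3 aryl group, setting the quaternary centre anti to aryl; allyl delivered first to C5 or C7 can reach C3a by a [3,3] shift to the more stable cross-conjugated dienone.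

Step 13
Reactants: 22 (2R,3S,3aS)-5,7-dimethoxy-2-methyl-3a-(prop-2-en-1-yl)-3-(3,4,5-trimethoxyphenyl)-3,3a-dihydro-1-benzofuran-6(2H)-one
Product: 24 (2R,3S,3aR,5S)-5,7-dimethoxy-2-methyl-3a-(prop-2-en-1-yl)-3-(3,4,5-trimethoxyphenyl)-3,3a,4,5-tetrahydro-1-benzofuran-6(2H)-one, via lithium enolate 23 (not isolated)
Conditions: LiBH(s-Bu)3, THF, −78 °C; then t-BuCO2H, −78 °C
Reagents that add atoms: none
Why: Conjugate hydride reduction by the bulky borohydride at C4, the only β-carbon bearing hydrogen (C7a is a fully substituted vinylogous-ester carbon and the carbonyl is flanked by two methoxy-bearing carbons), gives enolate 23, and kinetic protonation at C5 by a hindered acid from the face opposite the pseudo-axial 3a-allyl group should place the 5-methoxy group cis to allyl (5S).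

## Compound list

1 | syringaldehyde (4-hydroxy-3,5-dimethoxybenzaldehyde) | COc1cc(C=O)cc(OC)c1O | starting material
2 | 4-(benzyloxy)-3,5-dimethoxybenzaldehyde | COc1cc(C=O)cc(OC)c1OCc1ccccc1 | intermediate
3 | 4-(benzyloxy)-2-bromo-3,5-dimethoxybenzaldehyde | COc1cc(C=O)c(Br)c(OC)c1OCc1ccccc1 | intermediate
4 | 4-(benzyloxy)-2-hydroxy-3,5-dimethoxybenzaldehyde | COc1cc(C=O)c(O)c(OC)c1OCc1ccccc1 | intermediate
5 | 5-bromo-1,2,3-trimethoxybenzene | COc1cc(Br)cc(OC)c1OC | starting material
6 | (3,4,5-trimethoxyphenyl)magnesium bromide | COc1cc([Mg]Br)cc(OC)c1OC | intermediate (not isolated)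
7 | rac-3-(benzyloxy)-6-[hydroxy(3,4,5-trimethoxyphenyl)methyl]-2,4-dimethoxyphenol | Oc1c(OC)c(OCc2ccccc2)c(OC)cc1C(O)c1cc(OC)c(OC)c(OC)c1 | intermediate
8 | rac-3-(benzyloxy)-2,4-dimethoxy-6-[(4-methylbenzenesulfonyl)(3,4,5-trimethoxyphenyl)methyl]phenol | Oc1c(OC)c(OCc2ccccc2)c(OC)cc1C(c1cc(OC)c(OC)c(OC)c1)S(=O)(=O)c1ccc(C)cc1 | intermediate
9 | tert-butyl bromoacetate | BrCC(=O)OC(C)(C)C | starting material
10 | quinine or quinidine (the SMILES of 10, 11, 13 and 14 omit the stereocentres of the alkaloid) | COC1=CC2=C(C=CN=C2C=C1)C(C3CC4CCN3CC4C=C)O | starting material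
11 | N-[2-(tert-butoxy)-2-oxoethyl]quininium or -quinidinium bromide (alkylated at the quinuclidine nitrogen) | COC1=CC2=C(C=CN=C2C=C1)C(C3CC4CC[N+]3(CC(=O)OC(C)(C)C)CC4C=C)O.[Br-] | intermediate
12 | 3-(benzyloxy)-2,4-dimethoxy-6-[(3,4,5-trimethoxyphenyl)methylidene]cyclohexa-2,4-dien-1-one (ortho-quinone methide) | O=C1C(OC)=C(OCc2ccccc2)C(OC)=CC1=Cc1cc(OC)c(OC)c(OC)c1 | intermediate (not isolated)
13 | quininium or quinidinium 2-(tert-butoxy)-2-oxoethan-1-ide (ammonium ylide of 11) | COC1=CC2=C(C=CN=C2C=C1)C(C3CC4CC[N+]3([CH-]C(=O)OC(C)(C)C)CC4C=C)O | intermediate (not isolated)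
14 | N-[(2R,3S)-3-[4-(benzyloxy)-3,5-dimethoxy-2-oxidophenyl]-1-(tert-butoxy)-1-oxo-3-(3,4,5-trimethoxyphenyl)propan-2-yl]quininium or -quinidinium (phenoxide–ammonium betaine) | COC1=CC2=C(C=CN=C2C=C1)C(C3CC4CC[N+]3([C@@H](C(=O)OC(C)(C)C)[C@@H](c5cc(OC)c(OC)c(OC)c5)c5cc(OC)c(OCc6ccccc6)c(OC)c5[O-])CC4C=C)O | intermediate (not isolated)
15 | tert-butyl (2S,3S)-6-(benzyloxy)-5,7-dimethoxy-3-(3,4,5-trimethoxyphenyl)-2,3-dihydro-1-benzofuran-2-carboxylate (trans) | c12cc(OC)c(OCc3ccccc3)c(OC)c1O[C@H](C(=O)OC(C)(C)C)[C@H]2c1cc(OC)c(OC)c(OC)c1 | intermediate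
16 | [(2S,3S)-6-(benzyloxy)-5,7-dimethoxy-3-(3,4,5-trimethoxyphenyl)-2,3-dihydro-1-benzofuran-2-yl]methanol | c12cc(OC)c(OCc3ccccc3)c(OC)c1O[C@H](CO)[C@H]2c1cc(OC)c(OC)c(OC)c1 | intermediate
17 | [(2S,3S)-6-(benzyloxy)-5,7-dimethoxy-3-(3,4,5-trimethoxyphenyl)-2,3-dihydro-1-benzofuran-2-yl]methyl 4-methylbenzenesulfonate | c12cc(OC)c(OCc3ccccc3)c(OC)c1O[C@H](COS(=O)(=O)c3ccc(C)cc3)[C@H]2c1cc(OC)c(OC)c(OC)c1 | intermediate
18 | (2R,3S)-6-(benzyloxy)-5,7-dimethoxy-2-methyl-3-(3,4,5-trimethoxyphenyl)-2,3-dihydro-1-benzofuran | c12cc(OC)c(OCc3ccccc3)c(OC)c1O[C@H](C)[C@H]2c1cc(OC)c(OC)c(OC)c1 | intermediate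
19 | (2R,3S)-5,7-dimethoxy-2-methyl-3-(3,4,5-trimethoxyphenyl)-2,3-dihydro-1-benzofuran-6-ol | c12cc(OC)c(O)c(OC)c1O[C@H](C)[C@H]2c1cc(OC)c(OC)c(OC)c1 | intermediate
20 | allyltrimethylsilane | C=CC[Si](C)(C)C | starting material
21 | (2R,3R)-5,7-dimethoxy-2-methyl-6-oxo-3-(3,4,5-trimethoxyphenyl)-2,3-dihydro-6H-1-benzofuran-3a-ylium (phenoxonium cation, drawn with the charge on C3a) | [C+]12C=C(OC)C(=O)C(OC)=C1O[C@H](C)[C@H]2c1cc(OC)c(OC)c(OC)c1 | intermediate (not isolated)
22 | (2R,3S,3aS)-5,7-dimethoxy-2-methyl-3a-(prop-2-en-1-yl)-3-(3,4,5-trimethoxyphenyl)-3,3a-dihydro-1-benzofuran-6(2H)-one (allyl anti to aryl) | C=CC[C@]12C=C(OC)C(=O)C(OC)=C1O[C@H](C)[C@H]2c1cc(OC)c(OC)c(OC)c1 | intermediate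
23 | lithium (2R,3S,3aR)-5,7-dimethoxy-2-methyl-3a-(prop-2-en-1-yl)-3-(3,4,5-trimethoxyphenyl)-2,3,3a,4-tetrahydro-1-benzofuran-6-olate | C=CC[C@]12CC(OC)=C([O-])C(OC)=C1O[C@H](C)[C@H]2c1cc(OC)c(OC)c(OC)c1.[Li+] | intermediate (not isolated)
24 | (2R,3S,3aR,5S)-5,7-dimethoxy-2-methyl-3a-(prop-2-en-1-yl)-3-(3,4,5-trimethoxyphenyl)-3,3a,4,5-tetrahydro-1-benzofuran-6(2H)-one | C=CC[C@]12C[C@H](OC)C(=O)C(OC)=C1O[C@H](C)[C@H]2c1cc(OC)c(OC)c(OC)c1 | target

## Step count and risks

Total steps: 13. Longest linear sequence: 12 (steps 1–5 and 7–13; step 6 is a one-step side branch).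

Steps most likely to fail:

1. Step 12. The allylsilane may attack a methoxy-bearing ortho carbon or the aryl-shielded face instead of C3a anti to aryl, the cation may be captured by solvent or acetate, or the trimethoxyphenyl ring may be over-oxidised. The fallback separates oxidation from C–C bond formation. It sets out from 19, which would be oxidised with PhI(OAc)2 in MeOH at 0 °C to the ortho-quinone monoketal (2R,3S)-5,5,7-trimethoxy-2-methyl-3-(3,4,5-trimethoxyphenyl)-2,3-dihydro-1-benzofuran-6(5H)-one F3. F3 would then be ionised with BF3·OEt2 in CH2Cl2 at −78 °C in the presence of allyltrimethylsilane 20 (Lewis-acid Hosomi–Sakurai allylation of a quinone monoketal). Gentle warming would let any ortho-allyl adduct shift by [3,3] rearrangement, and the sequence comes back to the route at 22.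

2. Step 13. Hydride may add 1,2 to the carbonyl; protonation of the enolate may occur on the allyl face (the stereoelectronically preferred axial approach competes with the steric preference); and the α-methoxy ketone may epimerise during work-up. The fallback sets out from 22 and uses copper hydride conjugate hydrosilylation ([(Ph3P)CuH]6 cat., PhMe2SiH, toluene, rt) to give the isolable silyl enol ether (2R,3S,3aR)-6-{[dimethyl(phenyl)silyl]oxy}-5,7-dimethoxy-2-methyl-3a-(prop-2-en-1-yl)-3-(3,4,5-trimethoxyphenyl)-2,3,3a,4-tetrahydro-1-benzofuran F4. F4 would be protonated in a separate, tunable step (Bu4NF, AcOH, THF, −78 °C) to return to the route at 24. Any (2R,3S,3aR,5R)-5,7-dimethoxy-2-methyl-3a-(prop-2-en-1-yl)-3-(3,4,5-trimethoxyphenyl)-3,3a,4,5-tetrahydro-1-benzofuran-6(2H)-one F5 would be separated and returned to F4 by soft enolisation (PhMe2SiCl, Et3N, NaI, MeCN), since C5 is the only enolisable position.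

3. Step 7. The chiral ammonium group may discriminate poorly between the faces of this electron-rich, hindered quinone methide, or the ylide may add slowly. The fallback replaces reagent control by a separable covalent auxiliary and sets out from 8. Commercial (−)-menthyl chloroacetate would be quaternised with trimethylamine to [2-{[(1R,2S,5R)-5-methyl-2-(propan-2-yl)cyclohexyl]oxy}-2-oxoethyl]trimethylammonium chloride F1. F1 and 8 with Cs2CO3 in CH2Cl2 (the racemic ammonium ylide [4+1] protocol) should give the trans esters as two diastereomers. Crystallisation or chromatography would provide (1R,2S,5R)-menthyl (2S,3S)-6-(benzyloxy)-5,7-dimethoxy-3-(3,4,5-trimethoxyphenyl)-2,3-dihydro-1-benzofuran-2-carboxylate F2. LiAlH4 reduction of F2 comes back to the route at 16.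

## Further compounds

F1 | step 7 | [2-{[(1R,2S,5R)-5-methyl-2-(propan-2-yl)cyclohexyl]oxy}-2-oxoethyl]trimethylammonium chloride | C[C@@H]1CC[C@H]([C@@H](C1)OC(=O)C[N+](C)(C)C)C(C)C.[Cl-]
F2 | step 7 | (1R,2S,5R)-menthyl (2S,3S)-6-(benzyloxy)-5,7-dimethoxy-3-(3,4,5-trimethoxyphenyl)-2,3-dihydro-1-benzofuran-2-carboxylate | C[C@@H]1CC[C@H]([C@@H](C1)OC(=O)[C@H]2Oc3c(OC)c(OCc4ccccc4)c(OC)cc3[C@@H]2c2cc(OC)c(OC)c(OC)c2)C(C)C
F3 | step 12 | (2R,3S)-5,5,7-trimethoxy-2-methyl-3-(3,4,5-trimethoxyphenyl)-2,3-dihydro-1-benzofuran-6(5H)-one | C12=CC(OC)(OC)C(=O)C(OC)=C1O[C@H](C)[C@H]2c1cc(OC)c(OC)c(OC)c1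
F4 | step 13 | (2R,3S,3aR)-6-{[dimethyl(phenyl)silyl]oxy}-5,7-dimethoxy-2-methyl-3a-(prop-2-en-1-yl)-3-(3,4,5-trimethoxyphenyl)-2,3,3a,4-tetrahydro-1-benzofuran | C=CC[C@]12CC(OC)=C(O[Si](C)(C)c3ccccc3)C(OC)=C1O[C@H](C)[C@H]2c1cc(OC)c(OC)c(OC)c1
F5 | step 13 | (2R,3S,3aR,5R)-5,7-dimethoxy-2-methyl-3a-(prop-2-en-1-yl)-3-(3,4,5-trimethoxyphenyl)-3,3a,4,5-tetrahydro-1-benzofuran-6(2H)-one | C=CC[C@]12C[C@@H](OC)C(=O)C(OC)=C1O[C@H](C)[C@H]2c1cc(OC)c(OC)c(OC)c1
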